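(The numbers in the tables come from a simulation from invented constants.)

- The pitfall is to take the highest reading of the grey run, 16.7 % at 0.833 h, for the top of this flask: it carries a scatter of 0.5 percentage points, and the top can lie between readings.

| flask | left-handed substrate | right-handed substrate | solid reagent | remark | time |
|---|---|---|---|---|---|
| grey | 0.020 M | 0.020 M | 0.080 M | the very flask that is asked about, followed so far |  |
| flask | 0.020 M | 0.020 M | 0.0800 M |  | 10 h |

grey run (percent of the left-handed substrate and right-handed substrate together charged)

| time / h | achiral form / % | left-handed product / % |
|---|---|---|
| 0.167 | 10.0 | 0 |
| 0.417 | 15.5 | 1.2 |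
| 0.833 | 16.7 | 0.4 |
| 2.00 | 9.5 | 2.9 |
| 5.00 | 1.6 | 3.8 |

(readings scatter by 0.5 percentage points)

* the moment within 10 h at which there is most achiral form
* the amount of achiral form, in percent of the left-handed substrate and right-handed substrate together charged, at that time
* earliest time at which at least nineteen twentieths of that best amount are there
* latest time at which they still are

- partner is single-handed; left-handed substrate and right-handed substrate are mirror images of each other, charged as a racemate, each of them at the stated concentration
- solid reagent is a solid; its amount is given per volume of the solution
- at the start none of the solid reagent is in solution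
- the handed part of partner does not stay in what it makes, so the products of the two hands are mirror images too

- The grey run is this flask followed so far, so we reckon its achiral form as a consecutive first-order curve: an amplitude times the difference of a slow and a fast exponential, set by a fall rate and a rise rate.
- An error in the amplitude scales the best amount in proportion and leaves the times unmoved.
- The time of the top is the logarithm of the rate ratio over the rate difference, so an error common to both rates moves it in full proportion although the ratio stays; the half-width of the window goes as one over the square root of their product.
- The fall rate needs care, since it carries the amplitude back to the start, and its reading at 5.00 h, 1.6 %, is smaller than 9.5 % at 2.00 h under the same scatter.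
- The time limit does not matter here: the grey readings are already falling at 2.00 h, earlier than 10 h.
- Those two tail readings give 0.594 h⁻¹: this is the fall rate, the logarithmic drop of the achiral form per hour along the tail.
- Carried back to the start, the tail gives an amplitude of 31.2 % of the charge, and the gap below it at 0.417 h gives a rise rate of 3.03 h⁻¹.
- The top, where making and loss balance, comes at the logarithm of the rate ratio over the rate difference, 0.669 h, with 16.8 %.
- Near the top the curve bends by the product of the rates, so the asked share holds for 0.236 h either side, from 0.433 h to 0.905 h.
- The forecast, “a simple make-then-lose curve”, gives 0.67 h and 17.1 %, higher than our height, with a window from 0.46 h to 0.95 h, which closes later than ours.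
- This flask gives its top at 0.651 h with 17.6 %, and the window runs from 0.447 h to 0.927 h.

    partner + left-handed substrate → left-handed product (k = 0.0321 M⁻¹ s⁻¹)
    partner + right-handed substrate → right-handed product (k = 0.00278 M⁻¹ s⁻¹)
    left-handed substrate ⇌ achiral form (K = 1.75, k = 2.31 × 10⁻⁴ s⁻¹)
    right-handed substrate ⇌ achiral form (K = 1.75, k = 2.31 × 10⁻⁴ s⁻¹)
    achiral form → waste (k = 4.15 × 10⁻⁴ s⁻¹)
    achiral form → decomposed reagent (k = 1.55 × 10⁻⁴ s⁻¹)
    left-handed product ⇌ right-handed product (k = 1.23 × 10⁻⁴ s⁻¹)
    solid reagent ⇌ partner, rate k8*(cs8 - [partner]) while solid is left; crystals form when [partner] > cs8 (solubility = 1.60 mM, k = 4.43 × 10⁻⁴ s⁻¹)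

- The neighbouring flask has the same charge but is read at 2.5 h. Our amplitude and fall rate give it 7.06 % achiral form, and it holds 7.50 %, which is more by 0.44 points. Carrying that amount forward at the same fall rate gives 1.70 % at 5.00 h, and this flask holds 1.77 % of achiral form at that time.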